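A pitfall in counting chains is to divide reacted monomer by the initiator charged, as if each Q began a chain, when G, a further species, may take Q first.

all flasks: Q 0.20 mM; G 0.23 mM
- dawn: X 10 mM (fed, over 50 h); E 0.60 mM; run made earlier
- spring: X 15 mM (fed, over 50 h); E 0.60 mM; run made earlier
- flask: X 20 mM (fed, over 50 h); E 0.600 mM; time 2.5 d

| run | time / d | D / % | X / % |
|---|---|---|---|
| dawn | 0.250 | 0.2 | 11.9 |
| dawn | 0.500 | 0.1 | 24.1 |
| dawn | 1.25 | 0.9 | 59.2 |
| dawn | 3.00 | 3.3 | 96.1 |
| spring | 0.417 | 0.1 | 19.2 |
| spring | 1.04 | 0.6 | 48.5 |
| spring | 2.08 | 3.2 | 97.2 |
| spring | 3.00 | 5.0 | 95.2 |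

(each reading ± 0.3 percentage points)

- average number of monomer units in a chain (chains begun, living or dead) at 2.5 d
- part of the X that has reacted at 2.5 d

- the average divides the monomer in chains by the number of chains begun, living and dead together
- the earlier runs do not show the number of chains; that part of a forecast is a guess
- percentages count the whole charge, also what has not yet gone in

1. Fastest rung, inferred from the readings. In the dawn run, D at 0.250 d reads 0.2% of the charge, or 0.0200 mM, less than the 0.20 mM of Q. Q therefore did not turn at once into chains, and G may remove it instead.

2. Suppose Q and G pair one to one. Q is then the limiting reagent, being charged below G, and the quantity to carry is the Q margin −0.0300 mM, Q charged minus G charged. A negative margin leaves no Q beyond what slips past G.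

3. Middle rung: the feed. In the dawn run at 1.25 d, X reads 59.2% with 60.0% fed, so X stands close to what has gone in.

4. Slowest rung: reaction. After the feed, D in the spring run climbs from 3.2% to 5.0%, which reads as a half-life of X near 34.4 d, long against the feed. My own reckoning puts c in the flask near that spring reading.

5. Counting every Q as a chain gives the spring run an average of 3.75 at 3.00 d. With a negative margin, I expect dp far above that, though the runs give no figure.

6. The forecast says dp 8 and c 5.3%, noting that “G may scavenge it and initiation looks slow”. Its c lies near mine, while its dp is a guess.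

7. The flask gives dp 1290 and c 5.17%.

    X + Q → J + D (k = 0.720 M⁻¹ min⁻¹)
    X + J → D + J, rate k2*[J]*[X] (k = 53.0 M⁻¹ min⁻¹)
    J + E → L (k = 0.390 M⁻¹ min⁻¹)
    Q + G → Z (k = 480 M⁻¹ min⁻¹)

In the flask, Q has a half-life of 0.10 h against G, far shorter than the 3.3 d that the X + Q step gives X with Q held at its charge. At 2.50 d, Z stands at 0.199 mM, nearly all of the Q, and the margin −0.0300 mM appears as G left over, 13% of its charge. In a neighbour flask with 0.80 mM of Q, the other charges held, the margin is 0.570 mM, positive; that neighbour gives dp 48.0 and c >99.9%.

The readings come from a simulation on assumed constants; scatter was added.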